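The cyclohexene ring C (C1–C10–C9–C8–C7–C11, cedrane numbering) holds the C10 oxygen and the C8 carboxyl in a 1,4-relation. The bare, stereo-free C9 sits between them, which is the retron of a one-carbon homologation of a β-keto ester. Deleting C9 shrinks the bicyclo[3.2.1]octene to a norbornanone β-keto ester. Its rings A and B and four stereocentres arise in one intramolecular Diels–Alder reaction of a 2-silyloxycyclopentadiene. The key step re-inserts C9 with a zinc carbenoid (donor–acceptor cyclopropanolate, cleavage of the C8–C10 bond). Iodination and elimination in the same flask then deliver ring C as its γ-oxo-enoate. The precursor is the tricyclic tert-butyl β-keto ester 17.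

Key step: step 10

Numbering (cedrane, used for all tricyclic compounds):
- C1 is the spiro quaternary carbon, C2 the CH bearing the formyl carbon, C3 and C4 are CH2, and C5 is the ring-fusion CH.
- C6 is the quaternary carbon (CH3, CH2OH), C7 the bridgehead CH, C8 is =C(CO2H), C9 is =CH, C10 is CH–O, and C11 is the CH2 bridge.
- Ring A = C1–C5. Ring B = C1, C5, C6, C7, C11. Ring C = C1, C10, C9, C8, C7, C11.
- In the 9-nor compounds C8 is bonded directly to C10.
- exo means on the side of the C11 bridge; endo means on the side of the C5–C6 bridge.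

Assumption: the SMILES is read as exo CH3 and endo CH2OH at C6, endo H at C5, endo acyloxy at C10, and the formyl group at C2 on the C11 side.

Remark: both conjugated and unconjugated cyclopentenone isomers feed the same pool of silyloxycyclopentadienes, so the ring position of the double bond before step 5 is of no consequence.

Stereocentres: C2 is set in step 1; C1, C5, C6 and C7 in step 5; C10 in step 11; the Z-alkene in step 15.

Step 1
Reactants: 1 (1S,5R)-2-oxabicyclo[3.3.0]oct-6-en-3-one; 2 4-iodobut-1-ene
Product: 4 (3S,3aS,6aS)-3-(but-3-en-1-yl)-3,3a,6,6a-tetrahydro-2H-cyclopenta[b]furan-2-one, via lithium enolate 3 (not isolated)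
Conditions: LiN(iPr)2, THF, −78 °C; 2, DMPU, −78 → −20 °C
Reagents that add atoms: none
Why: Lactone enolate alkylation (SN2 on a primary iodide), in which the cup-shaped cis-bicyclo[3.3.0] enolate should be attacked on its convex face, so the chain ends up cis to H-3a and sets the future C2 stereocentre.

Step 2
Reactants: 4 butenyl lactone
Product: 5 (2S)-2-[(1S,5S)-5-hydroxycyclopent-2-en-1-yl]-N-methoxy-N-methylhex-5-enamide
Conditions: MeNH(OMe)·HCl, AlMe3, CH2Cl2, 0 °C → rt; aq. potassium sodium tartrate
Reagents that add atoms: N,O-dimethylhydroxylamine hydrochloride, Cl.CNOC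
Why: Weinreb aminolysis of a lactone with the aluminium amide opens the ring irreversibly and touches no stereocentre.

Step 3
Reactants: 5 hydroxy Weinreb amide
Product: 7 (2S)-N-methoxy-N-methyl-2-(5-oxocyclopent-1-en-1-yl)hex-5-enamide, via cyclopent-3-enone 6 (not isolated)
Conditions: Dess–Martin periodinane, CH2Cl2, 0 °C → rt; then DBU (10 mol %), CH2Cl2, rt
Reagents that add atoms: none
Why: Dess–Martin oxidation followed by base-catalysed β,γ → α,β enone isomerisation through the doubly activated ring C–H erases the two ring stereocentres on purpose, while the side-chain centre, acidified only by the amide, should stay intact.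

Step 4
Reactants: 7 cyclopentenone amide; 8 methyl methacrylate
Product: 9 methyl (2E,6S)-6-[methoxy(methyl)carbamoyl]-2-methyl-6-(5-oxocyclopent-1-en-1-yl)hex-2-enoate
Conditions: 8 (10 equiv), RuCl2(H2IMes)(=CH-C6H4-2-OiPr) (second-generation Hoveyda–Grubbs catalyst, 5 mol %), CH2Cl2, 40 °C
Reagents that add atoms: none
Why: Olefin cross-metathesis of a terminal alkene with a 1,1-disubstituted acrylate should give the favoured E-trisubstituted enoate, the trisubstituted electron-poor ring enone being inert.

Step 5
Reactants: 9 enone enoate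
Product: 12 Diels–Alder adduct (9-norcedr-8(10)-ene: OTBS at C10; exo CH3 and endo CO2Me at C6; CON(OMe)Me at C2 on the C11 side; endo H at C5), via cross-conjugated dienol ether 10 (not isolated), via 1-alkyl-2-silyloxy diene 11 (not isolated)
Conditions: TBSOTf (1.2 equiv), Et3N, CH2Cl2, 0 °C; aq. NaHCO3; then toluene (0.01 M), BHT, 100 °C
Reagents that add atoms: tert-butyldimethylsilyl triflate, CC(C)(C)[Si](C)(C)OS(=O)(=O)C(F)(F)F
Why: Soft enolisation gives 10 and a [1,5]-H shift gives 11, the only isomer whose three-atom tether reaches the dienophile; its intramolecular Diels–Alder reaction (enol-ether terminus to enoate β-carbon, tether exo, ester endo) should translate the E-alkene into exo CH3/endo CO2Me at C6 and set C1, C5 and C7, the diene face being chosen by C2, which turns its H toward the OTBS group and its amide toward C11.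

Step 6
Reactants: 12 Diels–Alder adduct
Product: 13 hydroxy aldehyde (as 12 but endo CH2OH at C6 and CHO at C2)
Conditions: LiAlH4, THF, −78 → 0 °C; aq. potassium sodium tartrate
Reagents that add atoms: none
Why: Hydride reduction takes the ester to the primary alcohol and stops at the chelated tetrahedral intermediate of the Weinreb amide, which releases the aldehyde only on work-up, while the silyl enol ether shields the C10 carbonyl.

Step 7
Reactants: 13 hydroxy aldehyde
Product: 14 keto acetal alcohol (9-norcedran-10-one: CH(OMe)2 at C2; endo CH2OH at C6)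
Conditions: HC(OMe)3, camphorsulfonic acid (5 mol %), MeOH, 0 °C → rt; aq. NaHCO3
Reagents that add atoms: trimethyl orthoformate, COC(OC)OC
Why: Acid-catalysed acetalisation with concurrent protodesilylation of the enol ether should trap the aldehyde before C2 can epimerise, and the ketone next to quaternary C1 is too hindered to be ketalised.

Step 8
Reactants: 14 keto acetal alcohol
Product: 15 TBS ether of 14
Conditions: TBSCl, imidazole, DMF, rt
Reagents that add atoms: tert-butyldimethylsilyl chloride, CC(C)(C)[Si](C)(C)Cl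
Why: Standard silylation of a primary alcohol, with no stereocentre involved.

Step 9
Reactants: 15 silyl ether ketone
Product: 17 tert-butyl β-keto ester (15 with exo CO2tBu at C8), via lithium enolate 16 (not isolated)
Conditions: LiN(SiMe3)2 (2.2 equiv), THF, −78 °C; tert-butyl 1H-imidazole-1-carboxylate, −78 → 0 °C; aq. NH4Cl
Reagents that add atoms: tert-butyl 1H-imidazole-1-carboxylate, CC(C)(C)OC(=O)n1ccnc1
Why: Mander-type C-acylation of the only possible enolate (C1 is quaternary) with an N-alkoxycarbonylimidazole should occur on the exo face, and the new C8 centre is of no consequence because it is planarised in step 10.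

Step 10
Reactants: 17 tert-butyl β-keto ester
Product: 22 γ-oxo-enoate (tert-butyl 10-oxocedr-8-ene-8-carboxylate core: CH(OMe)2 at C2; exo CH3 and endo CH2OTBS at C6), via ethylzinc enolate 18 (not isolated), via zinc cyclopropanolate 19 (not isolated), via ring-expanded zinc enolate 20 (not isolated), via tertiary iodide 21 (not isolated)
Conditions: Et2Zn, CH2I2, CH2Cl2, 0 °C; 17, 0 °C → rt; I2, 0 °C; then aq. Na2S2O3 and DBU, rt
Reagents that add atoms: diiodomethane, ICI
Why: Et2Zn deprotonates 17 to zinc enolate 18, whose C8 attacks the carbenoid EtZnCH2I on the open exo face, the zinc homoenolate adds to the C10 ketone to give donor–acceptor cyclopropanolate 19, push–pull cleavage of the shared C8–C10 bond (a retro-aldol-type fragmentation driven by loss of cyclopropane and norbornane strain) gives ester enolate 20, I2 converts it into tertiary iodide 21 and DBU into 22. The closest known reaction type is the zinc-carbenoid chain extension of β-keto esters to γ-keto esters, known also as a ring expansion of cyclic β-keto esters and in tandem with iodination–elimination to γ-oxo-enoates. Ring C is closed not end to end but by 3-exo-trig closure onto the ketone followed by scission of the zero-atom bridge of the bicyclo[3.1.0] unit, which turns the five-membered ring C1–C10–C8–C7–C11 into the six-membered ring. No stereocentre is created in 22 (C8, C9 and C10 are sp2; the transient centres of 19 and 21 follow exo attack and vanish), and the five existing ones cannot epimerise because C1 and C6 are quaternary, C7 is a bridgehead and C2 and C5 carry no acidifying group. Site selectivity of the insertion is secured because only the C8–C10 bond lies between the alkoxide donor and the ester acceptor, and the elimination can only run toward C9, whose hydrogens are α to the ketone, since a C7=C8 bridgehead alkene is forbidden. Chemoselectivity is secured by timing, because 17 holds no alkene that the carbenoid could cyclopropanate, and TBS ether, acetal and tert-butyl ester tolerate the neutral zinc reagents.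

Step 11
Reactants: 22 γ-oxo-enoate
Product: 23 endo (equatorial) C10 allylic alcohol
Conditions: NaBH4, CeCl3·7H2O, MeOH, −78 °C
Reagents that add atoms: none
Why: Luche 1,2-reduction, in which hydride should arrive from the exo face (C11 side) because the C5–C6 bridge with its endo H and endo CH2OTBS closes the endo face, so that the C10 hydroxyl ends up endo.

Step 12
Reactants: 24 9-bromononanoic acid
Product: 25 (8-carboxyoctyl)triphenylphosphonium bromide
Conditions: PPh3, MeCN, reflux
Reagents that add atoms: triphenylphosphine, c1ccc(cc1)P(c1ccccc1)c1ccccc1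
Why: SN2 quaternisation of a phosphine by a primary bromide.

Step 13
Reactants: 26 heptane-1,7-diol
Product: 27 7-[(tert-butyldimethylsilyl)oxy]heptan-1-ol
Conditions: 26 (3 equiv), TBSCl, imidazole, THF, rt
Reagents that add atoms: tert-butyldimethylsilyl chloride, CC(C)(C)[Si](C)(C)Cl
Why: Statistical monosilylation, biased toward the mono ether by the excess of diol.

Step 14
Reactants: 27 mono-TBS diol
Product: 28 7-[(tert-butyldimethylsilyl)oxy]heptanal
Conditions: TEMPO (10 mol %), PhI(OAc)2, CH2Cl2, rt
Reagents that add atoms: none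
Why: Oxoammonium (TEMPO) oxidation of a primary alcohol stops at the aldehyde and leaves the silyl ether alone.

Step 15
Reactants: 25 phosphonium salt; 28 aldehyde
Product: 30 (9Z)-16-[(tert-butyldimethylsilyl)oxy]hexadec-9-enoic acid, via carboxylate ylide 29 (not isolated)
Conditions: 25, NaN(SiMe3)2 (2.1 equiv), THF, 0 °C; 28, −78 °C → rt; cold dilute aq. HCl
Reagents that add atoms: none
Why: Wittig reaction of a non-stabilised ylide under lithium-free conditions, in which kinetic formation of the cis-oxaphosphetane should set the Z-alkene.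

Step 16
Reactants: 23 endo allylic alcohol; 30 side-chain acid
Product: 32 fully protected C10 ester, via mixed anhydride 31 (not isolated)
Conditions: 30, 2,4,6-trichlorobenzoyl chloride, Et3N, toluene, rt; then 23, DMAP, rt → 40 °C
Reagents that add atoms: none
Why: Yamaguchi esterification acylates the hindered secondary alcohol at oxygen, so C10 keeps its configuration.

Step 17
Reactants: 32 fully protected ester
Product: 33 target CNP0148862.2
Conditions: TFA/CH2Cl2/H2O (10:10:1), 0 °C → rt
Reagents that add atoms: water, O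
Why: Global acidolysis (loss of isobutene from the tert-butyl ester, acetal hydrolysis, cleavage of both primary TBS ethers) should spare the C10 ester, whose ionisation would need an allyl cation destabilised by the carboxyl group, and the absence of base protects the C2 centre α to the aldehyde.

Compound list
1 | (1S,5R)-2-oxabicyclo[3.3.0]oct-6-en-3-one, i.e. (3aR,6aS)-3,3a,6,6a-tetrahydro-2H-cyclopenta[b]furan-2-one | O=C1C[C@@H]2C=CC[C@@H]2O1 | starting material
2 | 4-iodobut-1-ene | C=CCCI | starting material
3 | lithium enolate of 1 | [Li]OC1=C[C@@H]2C=CC[C@@H]2O1 | intermediate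
4 | (3S,3aS,6aS)-3-(but-3-en-1-yl)-3,3a,6,6a-tetrahydro-2H-cyclopenta[b]furan-2-one (chain on the convex face) | O=C1[C@@H](CCC=C)[C@@H]2C=CC[C@@H]2O1 | intermediate
5 | (2S)-2-[(1S,5S)-5-hydroxycyclopent-2-en-1-yl]-N-methoxy-N-methylhex-5-enamide | O[C@H]1CC=C[C@H]1[C@@H](C(=O)N(C)OC)CCC=C | intermediate
6 | (2S)-N-methoxy-N-methyl-2-[(1S)-5-oxocyclopent-2-en-1-yl]hex-5-enamide | O=C1CC=C[C@H]1[C@@H](C(=O)N(C)OC)CCC=C | intermediate
7 | (2S)-N-methoxy-N-methyl-2-(5-oxocyclopent-1-en-1-yl)hex-5-enamide | O=C1CCC=C1[C@@H](C(=O)N(C)OC)CCC=C | intermediate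
8 | methyl methacrylate | C=C(C)C(=O)OC | starting material
9 | methyl (2E,6S)-6-[methoxy(methyl)carbamoyl]-2-methyl-6-(5-oxocyclopent-1-en-1-yl)hex-2-enoate | O=C1CCC=C1[C@@H](C(=O)N(C)OC)CC/C=C(\C)C(=O)OC | intermediate
10 | 2-silyloxy-3-alkylcyclopenta-1,3-diene (cross-conjugated TBS dienol ether of 9) | CC(C)(C)[Si](C)(C)OC1=CCC=C1[C@@H](C(=O)N(C)OC)CC/C=C(\C)C(=O)OC | intermediate
11 | 1-alkyl-2-silyloxycyclopenta-1,3-diene (reactive isomer of 10) | CC(C)(C)[Si](C)(C)OC1=C(CC=C1)[C@@H](C(=O)N(C)OC)CC/C=C(\C)C(=O)OC | intermediate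
12 | Diels–Alder adduct, 9-norcedr-8(10)-ene with OTBS at C10, exo CH3/endo CO2Me at C6, Weinreb amide at C2 on the C11 side | C[C@@]1(C(=O)OC)[C@H]2C[C@@]3(C(O[Si](C)(C)C(C)(C)C)=C2)[C@@H](C(=O)N(C)OC)CC[C@@H]13 | intermediate
13 | hydroxy aldehyde (endo CH2OH at C6, CHO at C2, enol ether kept) | C[C@@]1(CO)[C@H]2C[C@@]3(C(O[Si](C)(C)C(C)(C)C)=C2)[C@@H](C=O)CC[C@@H]13 | intermediate
14 | 9-norcedran-10-one with CH(OMe)2 at C2 and endo CH2OH at C6 | C[C@@]1(CO)[C@H]2C[C@@]3(C(=O)C2)[C@@H](C(OC)OC)CC[C@@H]13 | intermediate
15 | TBS ether of 14 | C[C@@]1(CO[Si](C)(C)C(C)(C)C)[C@H]2C[C@@]3(C(=O)C2)[C@@H](C(OC)OC)CC[C@@H]13 | intermediate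
16 | lithium enolate of 15 (C8=C10) | C[C@@]1(CO[Si](C)(C)C(C)(C)C)[C@H]2C[C@@]3(C(O[Li])=C2)[C@@H](C(OC)OC)CC[C@@H]13 | intermediate
17 | tert-butyl β-keto ester (exo CO2tBu at C8, ketone at C10) | C[C@@]1(CO[Si](C)(C)C(C)(C)C)[C@H]2C[C@@]3(C(=O)[C@@H]2C(=O)OC(C)(C)C)[C@@H](C(OC)OC)CC[C@@H]13 | intermediate
18 | ethylzinc enolate of 17 | C[C@@]1(CO[Si](C)(C)C(C)(C)C)[C@H]2C[C@@]3(C(O[Zn]CC)=C2C(=O)OC(C)(C)C)[C@@H](C(OC)OC)CC[C@@H]13 | intermediate
19 | exo-fused donor–acceptor cyclopropanolate (C8–C9–C10 three-membered ring, O–ZnEt at C10, ester at C8) | C[C@@]1(CO[Si](C)(C)C(C)(C)C)[C@H]2C[C@@]3([C@]4(O[Zn]CC)C[C@]24C(=O)OC(C)(C)C)[C@@H](C(OC)OC)CC[C@@H]13 | intermediate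
20 | ring-expanded zinc ester enolate (cedran-10-one, C8 enolate) | C[C@@]1(CO[Si](C)(C)C(C)(C)C)[C@H]2C[C@@]3(C(=O)CC2=C(O[Zn]CC)OC(C)(C)C)[C@@H](C(OC)OC)CC[C@@H]13 | intermediate
21 | tertiary α-iodo γ-keto ester (exo I at C8) | C[C@@]1(CO[Si](C)(C)C(C)(C)C)[C@H]2C[C@@]3(C(=O)C[C@@]2(I)C(=O)OC(C)(C)C)[C@@H](C(OC)OC)CC[C@@H]13 | intermediate
22 | γ-oxo-enoate (10-oxocedr-8-ene-8-carboxylate) | C[C@@]1(CO[Si](C)(C)C(C)(C)C)[C@H]2C[C@@]3(C(=O)C=C2C(=O)OC(C)(C)C)[C@@H](C(OC)OC)CC[C@@H]13 | intermediate
23 | endo C10 allylic alcohol | C[C@@]1(CO[Si](C)(C)C(C)(C)C)[C@H]2C[C@@]3([C@@H](O)C=C2C(=O)OC(C)(C)C)[C@@H](C(OC)OC)CC[C@@H]13 | intermediate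
24 | 9-bromononanoic acid | OC(=O)CCCCCCCCBr | starting material
25 | (8-carboxyoctyl)triphenylphosphonium bromide | [Br-].OC(=O)CCCCCCCC[P+](c1ccccc1)(c1ccccc1)c1ccccc1 | intermediate
26 | heptane-1,7-diol | OCCCCCCCO | starting material
27 | 7-[(tert-butyldimethylsilyl)oxy]heptan-1-ol | OCCCCCCCO[Si](C)(C)C(C)(C)C | intermediate
28 | 7-[(tert-butyldimethylsilyl)oxy]heptanal | O=CCCCCCCO[Si](C)(C)C(C)(C)C | intermediate
29 | sodium 9-(triphenyl-λ5-phosphanylidene)nonanoate | [Na+].[O-]C(=O)CCCCCCCC=P(c1ccccc1)(c1ccccc1)c1ccccc1 | intermediate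
30 | (9Z)-16-[(tert-butyldimethylsilyl)oxy]hexadec-9-enoic acid | OC(=O)CCCCCCC/C=C\CCCCCCO[Si](C)(C)C(C)(C)C | intermediate
31 | mixed anhydride of 30 and 2,4,6-trichlorobenzoic acid | O=C(CCCCCCC/C=C\CCCCCCO[Si](C)(C)C(C)(C)C)OC(=O)c1c(Cl)cc(Cl)cc1Cl | intermediate
32 | fully protected C10 ester (tBu ester, dimethyl acetal, two TBS ethers) | C[C@@]1(CO[Si](C)(C)C(C)(C)C)[C@H]2C[C@@]3([C@@H](OC(=O)CCCCCCC/C=C\CCCCCCO[Si](C)(C)C(C)(C)C)C=C2C(=O)OC(C)(C)C)[C@@H](C(OC)OC)CC[C@@H]13 | intermediate
33 | CNP0148862.2 | C[C@@]1(CO)[C@H]2C[C@@]3([C@@H](OC(=O)CCCCCCC/C=C\CCCCCCO)C=C2C(=O)O)[C@@H](C=O)CC[C@@H]13 | target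

Total step count: 17. Longest linear sequence: 13 (steps 1–11, 16, 17).

Steps most likely to fail

1. Step 10.
- What may go wrong: C-alkylation of the hindered zinc enolate may be slow. Protonation of the homoenolate (net α-methylation) or incomplete fragmentation of the cyclopropanolate could then compete.
- Fallback (radical instead of carbenoid; sets out from 17, comes back at 22): the sodium enolate of 17 (NaH, THF/DMPU) is alkylated with CH2I2 on the exo face to the α-iodomethyl β-keto ester F1.
- Bu3SnH/AIBN (benzene, 80 °C) then triggers a Dowd–Beckwith ring expansion. The primary radical attacks the C10 ketone in a 3-exo mode, and β-scission gives the ester-stabilised C8 radical. This should give the saturated γ-keto ester F2.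
- Dehydrogenation with IBX in DMSO, where only C9 can be enolised, gives 22.

2. Step 11.
- What may go wrong: facial selectivity may be poor. The acetal at C2 crowds the exo face of the C10 ketone, so hydride delivery from the endo face may compete.
- Fallback (inversion instead of direct control; sets out from 22, comes back at 32): the reduction is allowed to give the exo C10 alcohol F3.
- F3 is esterified with inversion in a Mitsunobu reaction with acid 30 (PPh3, DIAD, toluene). This gives 32 directly and replaces step 16.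

3. Step 17.
- What may go wrong: the tert-butyl ester may not cleave fully at an acid strength that the Z-alkene and the aldehyde tolerate. Acid-induced epimerisation at C2 or trifluoroacetylation of the alcohols are also possible.
- Fallback (staged, non-Brønsted unmasking; sets out from 32, comes back at 33): TMSOTf/2,6-lutidine (CH2Cl2, 0 °C) turns the tert-butyl ester into a silyl ester and the acetal into a lutidinium salt.
- Water then releases the bis-TBS aldehyde acid F4.
- HF·pyridine in THF/pyridine removes both TBS ethers to give 33.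

Further compounds
F1 | step 10 | α-iodomethyl β-keto ester (exo CH2I, endo CO2tBu at C8) | C[C@@]1(CO[Si](C)(C)C(C)(C)C)[C@H]2C[C@@]3(C(=O)[C@@]2(CI)C(=O)OC(C)(C)C)[C@@H](C(OC)OC)CC[C@@H]13
F2 | step 10 | saturated ring-expanded γ-keto ester (endo CO2tBu at C8) | C[C@@]1(CO[Si](C)(C)C(C)(C)C)[C@H]2C[C@@]3(C(=O)C[C@H]2C(=O)OC(C)(C)C)[C@@H](C(OC)OC)CC[C@@H]13
F3 | step 11 | exo C10 allylic alcohol (C10 epimer of 23) | C[C@@]1(CO[Si](C)(C)C(C)(C)C)[C@H]2C[C@@]3([C@H](O)C=C2C(=O)OC(C)(C)C)[C@@H](C(OC)OC)CC[C@@H]13
F4 | step 17 | bis-TBS aldehyde acid | C[C@@]1(CO[Si](C)(C)C(C)(C)C)[C@H]2C[C@@]3([C@@H](OC(=O)CCCCCCC/C=C\CCCCCCO[Si](C)(C)C(C)(C)C)C=C2C(=O)O)[C@@H](C=O)CC[C@@H]13
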